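**Retrosynthetic overview**

1. Numbering: C1 quaternary C(CH3), C2/C3 ring CH2, C4 C(OH)iPr, C5 ring-fusion CH, C6 CHOBz, C7 CH2, C8 =C(CH3), C9 =CH, C10 CHOAng. The strategy rests on the seven-membered ring C1-C5-C6-C7-C8-C9-C10: oxygenated C6 and methyl-bearing C8 flank C7, the quaternary C1 is bonded to C10, and the tertiary C4 oxygen next to C5 can carry silicon. The ring therefore divides into a three-carbon acylsilane C1=C5-C6(=O)Si and a four-carbon enolate C7-C8-C9-C10.
2. End game: the C10 angelate and C6 benzoate are cut back to a C10 allylboronate / C6 ketone, which comes from 1,6-protoboration of a C6(=O)-C7=C8-C9=C10 dienone; C6 is then set by hydroxyl-directed reduction.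
3. The dienone comes from a C8 ketone (methylenation, silylene removal, base isomerisation), and that ketone from a Brook-mediated [3+4] annulation of a cyclic alkoxy-acylsilane (Si bridging C6 and O4) with the lithium enolate of (E)-4-methoxybut-3-en-2-one.
4. The acylsilane comes from a hydroxy cyclopentene carbaldehyde and an aminosilyllithium; the aldehyde comes from (S)-terpinen-4-ol by ozonolysis and aldol ring contraction.
5. Ring order: cyclopentene first, then the temporary five-membered oxasilolane, then the seven-membered carbocycle (while the silacycle grows to a six-membered dioxasiline), and finally removal of the silacycle.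

Key step: step 9

Remark (assumption): the purchased (S)-(+)-terpinen-4-ol is assayed by chiral GC and, if needed, enriched by preparative chiral chromatography before step 1, because C4 is the only imported stereocentre.
Remark: C4 is never touched; its CIP label changes from S (compounds 1-3) to R (from 4 onward) only because substituent priorities change.
Remark: in the SMILES of the titanium-aluminium methylidene reagent of step 10, the chloride that bridges titanium and aluminium is written with formal charges (Al-, Cl+); the compound is neutral.

**Route**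

Step 1
Reactants: 1 (S)-(+)-terpinen-4-ol
Product: 2 (S)-terpinen-4-ol triethylsilyl ether
Conditions: TESOTf, 2,6-lutidine, CH2Cl2, 0 °C to rt
Reagents that add atoms: triethylsilyl triflate, CC[Si](CC)(CC)OS(=O)(=O)C(F)(F)F
Why: Silyl triflate silylation of a tertiary alcohol is reliable, and the ether prevents hemiketal formation and retro-aldol cleavage of the β-oxygenated aldehyde made next, while C4 is not involved.

Step 2
Reactants: 2 (S)-terpinen-4-ol triethylsilyl ether
Product: 3 (S)-3-isopropyl-6-oxo-3-(triethylsilyloxy)heptanal
Conditions: O3, CH2Cl2, -78 °C; then PPh3, -78 °C to rt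
Reagents that add atoms: ozone, [O-][O+]=O
Why: Ozonolysis with reductive work-up should cleave the only alkene to the 1,6-keto aldehyde without touching C4.

Step 3
Reactants: 3 (S)-3-isopropyl-6-oxo-3-(triethylsilyloxy)heptanal
Product: 4 (R)-5-isopropyl-2-methyl-5-(triethylsilyloxy)cyclopent-1-ene-1-carbaldehyde
Conditions: piperidine (0.2 equiv), AcOH (0.2 equiv), toluene, 60 °C
Reagents that add atoms: none
Why: Amine/acid-catalysed intramolecular aldol condensation (aldehyde enamine onto the methyl ketone, five-membered closure, dehydration into conjugation) is the standard ring contraction of p-menthene-derived 6-oxoheptanals, and the weakly basic medium should leave the β-silyloxy group in place.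

Step 4
Reactants: 4 (R)-5-isopropyl-2-methyl-5-(triethylsilyloxy)cyclopent-1-ene-1-carbaldehyde
Product: 5 (R)-5-hydroxy-5-isopropyl-2-methylcyclopent-1-ene-1-carbaldehyde (C1 to C6 of the target)
Conditions: HF·pyridine, pyridine, THF, 0 °C to rt
Reagents that add atoms: none
Why: Buffered fluoride desilylation frees the tertiary alcohol, and the electron-poor enal disfavours ionisation of the allylic carbinol.

Step 5
Reactants: 6 dichlorodiphenylsilane
Product: 7 chloro(diethylamino)diphenylsilane
Conditions: Et2NH (2.0 equiv), hexane, 0 °C to rt; filtration, distillation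
Reagents that add atoms: diethylamine, CCNCC
Why: Mono-aminolysis of a dichlorosilane (second equivalent of amine as HCl scavenger) stops at the chloro(amino)silane because the amino group deactivates silicon toward a second substitution.

Step 6
Reactants: 7 chloro(diethylamino)diphenylsilane
Product: 8 (diethylamino)diphenylsilyllithium (THF solution, titrated and used directly)
Conditions: Li granules (excess), THF, 0 °C
Reagents that add atoms: lithium metal, [Li]
Why: Reductive lithiation of aryl chlorosilanes with lithium is the standard entry to silyllithiums and is known to tolerate an amino group on silicon.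

Step 7
Reactants: 5 (R)-5-hydroxy-5-isopropyl-2-methylcyclopent-1-ene-1-carbaldehyde; 8 (diethylamino)diphenylsilyllithium
Product: 10 bicyclic oxasilolane carbinol (Si bonded to C6 and O4; both C6 epimers), via dilithium adduct 9 (not isolated)
Conditions: 8 (2.2 equiv; the first equivalent converts C4-OH into its lithium alkoxide), THF, -78 °C; then AcOH (3 equiv), -78 °C to rt
Reagents that add atoms: none
Why: Hard silyllithiums add 1,2 to enals (the β-carbon is fully substituted here), the lithium α-silyl alkoxide resists Brook shift at low temperature, and on protonation C4-OH displaces diethylamine from silicon (alcoholysis of the Si-N bond) to close the five-membered ring; C6 is not controlled and both epimers converge in step 8.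

Step 8
Reactants: 10 bicyclic oxasilolane carbinol
Product: 11 cyclic alkoxy-acylsilane (C6=O between C5 and Si; Si-O4 ring retained)
Conditions: (COCl)2, DMSO, CH2Cl2, -78 °C; Et3N, -78 to 0 °C
Reagents that add atoms: none
Why: Swern oxidation is the established mild conversion of α-silyl carbinols into acylsilanes without Brook cleavage, and the Si-O ring bond is inert to it.

Step 9
Reactants: 11 cyclic alkoxy-acylsilane; 12 (E)-4-methoxybut-3-en-2-one
Product: 16 silylene-bridged hydroazulenone (C8 ketone; C9=C10; C5=C6 enol ether in an O4-SiPh2-O6 dioxasiline), via lithium dienolate 13 (not isolated), via cyclopropanolate 14 (not isolated), via methoxy enolate 15 (not isolated)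
Conditions: LDA (1.15 equiv), 12, THF, -78 °C; add 11, -78 to -30 °C; then 0 °C; AcOH/THF quench
Reagents that add atoms: none
Why: Proposed new method: the kinetic enolate 13 should add through C7 to the acylsilane carbonyl C6, the alkoxide then takes silicon from carbon (1,2-Brook shift, which enlarges the five-membered oxasilolane to the six-membered dioxasiline), and the siloxyallyl anion closes 3-exo-trig onto the C8 ketone to give the cis-dialkenylcyclopropanolate 14. Charge-accelerated [3,3] shift of 14 (anionic oxy-Cope through a boat transition state) breaks C6-C8, forms C1-C10 and so closes the seven-membered carbocycle, and on warming the C8/C9 enolate 15 expels methoxide from C10 (E1cB) to leave the C9=C10 enone. The closest known reaction type is the Brook-rearrangement-mediated [3+4] annulation of acryloylsilanes with lithium enolates of alkenyl methyl ketones; not yet shown are a cyclic alkoxy-acylsilane and a fully substituted alkene terminus that becomes quaternary, although thermal divinylcyclopropane rearrangements are known to create angular methyl centres from methyl-substituted cyclopentene termini. The only new stereocentre, C1, is controlled by C4 through the O4-Si-O6 bridge, which keeps O6 on the face of the C4 oxygen, so that the breaking C6-C8 bond can align with the C5=C1 π bond only on the isopropyl face and C10 is delivered there, leaving the C1 methyl cis to the C4 oxygen. The step needs 1,2- rather than 1,4-addition (secured by the fully substituted β-carbon C1), a fast Brook shift (helped by the alkoxy ligand on silicon) and a robust enolate (the methoxy group stabilises it and later serves as the leaving group), and cyclopropanolate formation should be reversible so that only the productive diastereomer is drained.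

Step 10
Reactants: 16 silylene-bridged hydroazulenone
Product: 17 C8-methylidene triene (C9=C10, C8=CH2, C5=C6 enol silyl ether)
Conditions: Cp2Ti(μ-Cl)(μ-CH2)AlMe2 (Tebbe reagent), pyridine (cat.), THF/toluene, -40 to 0 °C; dilute NaOH work-up
Reagents that add atoms: Tebbe reagent, C[Al-]1(C)C[Ti](C2C=CC=C2)(C2C=CC=C2)[Cl+]1
Why: Tebbe methylenation uses a non-basic titanium methylidene, so the doubly activated C7 methylene should not be enolised and the Si-O bonds stay intact; the new carbon becomes the C8 methyl.

Step 11
Reactants: 17 C8-methylidene triene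
Product: 18 4-hydroxy-8-methylidene hydroazul-9-en-6-one (C5 epimers)
Conditions: HF·pyridine, pyridine, THF, 0 °C
Reagents that add atoms: none
Why: Fluoride cleaves both Si-O bonds (enol silyl ether and tertiary silyl ether), releasing the C6 ketone and C4-OH; C5 is protonated without control and is corrected in step 12.

Step 12
Reactants: 18 4-hydroxy-8-methylidene hydroazul-9-en-6-one
Product: 19 trans-fused hydroxy dienone (C6=O, C7=C8(CH3), C9=C10; C5-H trans to the C1 methyl)
Conditions: DBU, toluene, rt
Reagents that add atoms: none
Why: Amidine-base isomerisation through the C7 dienolate with γ-protonation at the exocyclic CH2 should give the more stable linear dienone, while reversible enolisation toward C5 equilibrates the ring fusion to the isomer with C6 anti to the isopropyl group and hydrogen-bonded to C4-OH.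

Step 13
Reactants: 19 trans-fused hydroxy dienone
Product: 20 C10 allylboronate with β,γ-unsaturated C6 ketone (C8=C9; used at once)
Conditions: B2pin2, CuCl (5 mol %), Xantphos (5 mol %), NaOtBu (10 mol %), MeOH (2 equiv), THF, 0 °C; pH 7 buffer
Reagents that add atoms: bis(pinacolato)diboron, CC1(C)OB(OC1(C)C)B1OC(C)(C)C(C)(C)O1
Why: Copper-catalysed 1,6-conjugate borylation (protoboration) of α,β,γ,δ-unsaturated ketones favours the δ-carbon when the β-carbon is disubstituted; the Cu-B unit should add to C9=C10 anti to the pseudoaxial C1 methyl, and kinetic α-protonation by methanol leaves the C8=C9 alkene.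

Step 14
Reactants: 20 C10 allylboronate ketone
Product: 21 C4,C6 anti-diol boronate
Conditions: Me4NBH(OAc)3, AcOH/MeCN (1:1), -20 °C
Reagents that add atoms: none
Why: Evans-Saksena reduction: the C4 alkoxide binds boron and delivers hydride intramolecularly to the C6 carbonyl on the face carrying C4-O, which sets C6 anti to C4-OH, and the reagent is too mild for the allylboronate or the alkene.

Step 15
Reactants: 21 C4,C6 anti-diol boronate
Product: 22 C6 benzoate boronate
Conditions: BzCl, pyridine, DMAP (cat.), CH2Cl2, 0 °C to rt
Reagents that add atoms: benzoyl chloride, O=C(Cl)c1ccccc1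
Why: DMAP-catalysed acylation takes the only secondary hydroxyl, since the tertiary C4-OH is inert and C10 is still masked as boron.

Step 16
Reactants: 22 C6 benzoate boronate
Product: 23 C10 allylic alcohol (C6 benzoate, C4-OH)
Conditions: NaBO3·4H2O, THF/H2O (1:1), rt
Reagents that add atoms: sodium perborate (NaBO3, used as tetrahydrate), [Na+].[O-]OB=O
Why: Perborate oxidation of the C-B bond proceeds by 1,2-migration with retention at C10 and without allylic transposition, and is mild enough for the benzoate.

Step 17
Reactants: 23 C10 allylic alcohol; 24 angelic acid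
Product: 26 target CNP0397959.1, via mixed anhydride 25 (not isolated)
Conditions: 24, 2,4,6-trichlorobenzoyl chloride, Et3N, toluene, rt; then 23, 80 °C
Reagents that add atoms: none
Why: Thermal acyl transfer from the mixed 2,4,6-trichlorobenzoic anhydride (Yamaguchi-type esterification without nucleophilic catalyst) is an established way to angeloylate hindered secondary alcohols without Z-to-E isomerisation, attack going to the less hindered angeloyl carbonyl while the tertiary C4-OH stays free.

**Compound list**

1 | (S)-(+)-terpinen-4-ol | CC1=CC[C@](O)(C(C)C)CC1 | starting material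
2 | (S)-terpinen-4-ol triethylsilyl ether | CC1=CC[C@](O[Si](CC)(CC)CC)(C(C)C)CC1 | intermediate
3 | (S)-3-isopropyl-6-oxo-3-(triethylsilyloxy)heptanal | O=CC[C@](O[Si](CC)(CC)CC)(C(C)C)CCC(C)=O | intermediate
4 | (R)-5-isopropyl-2-methyl-5-(triethylsilyloxy)cyclopent-1-ene-1-carbaldehyde | CC1=C(C=O)[C@](O[Si](CC)(CC)CC)(C(C)C)CC1 | intermediate
5 | (R)-5-hydroxy-5-isopropyl-2-methylcyclopent-1-ene-1-carbaldehyde | CC1=C(C=O)[C@](O)(C(C)C)CC1 | intermediate
6 | dichlorodiphenylsilane | Cl[Si](Cl)(c1ccccc1)c1ccccc1 | starting material
7 | chloro(diethylamino)diphenylsilane | CCN(CC)[Si](Cl)(c1ccccc1)c1ccccc1 | intermediate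
8 | (diethylamino)diphenylsilyllithium | CCN(CC)[Si]([Li])(c1ccccc1)c1ccccc1 | intermediate
9 | dilithium alkoxide of the open C6 α-(aminosilyl) carbinol (not isolated) | CC1=C(C(O[Li])[Si](N(CC)CC)(c2ccccc2)c2ccccc2)[C@](O[Li])(C(C)C)CC1 | intermediate
10 | bicyclic oxasilolane carbinol: 2,2-diphenyl-1,2-oxasilolane fused to the cyclopentene, Si on C6 (CHOH) and O4, C5=C1 alkene, both C6 epimers | CC1=C2C(O)[Si](c3ccccc3)(c3ccccc3)O[C@@]2(C(C)C)CC1 | intermediate
11 | cyclic alkoxy-acylsilane (C6=O between C5 and Si) | CC1=C2C(=O)[Si](c3ccccc3)(c3ccccc3)O[C@@]2(C(C)C)CC1 | intermediate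
12 | (E)-4-methoxybut-3-en-2-one | CO/C=C/C(C)=O | starting material
13 | lithium (E)-4-methoxybuta-1,3-dien-2-olate (not isolated) | C=C(O[Li])/C=C/OC | intermediate
14 | cis-dialkenylcyclopropanolate: cyclopropane C6-C7-C8, O6 in the dioxasiline, lithium alkoxide and (E)-methoxyvinyl on C8 (not isolated) | CC1=C2[C@@]3(C[C@]3(O[Li])/C=C/OC)O[Si](c3ccccc3)(c3ccccc3)O[C@@]2(C(C)C)CC1 | intermediate
15 | C10-methoxy cycloheptadiene C8/C9 lithium enolate (not isolated) | C[C@@]12[C@H](OC)C=C(O[Li])CC3=C1[C@@](CC2)(C(C)C)O[Si](c1ccccc1)(c1ccccc1)O3 | intermediate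
16 | silylene-bridged hydroazulenone (C8 ketone, C9=C10, C5=C6 enol silyl ether) | C[C@@]12C=CC(=O)CC3=C1[C@@](CC2)(C(C)C)O[Si](c1ccccc1)(c1ccccc1)O3 | intermediate
17 | C8-methylidene triene | C[C@@]12C=CC(=C)CC3=C1[C@@](CC2)(C(C)C)O[Si](c1ccccc1)(c1ccccc1)O3 | intermediate
18 | 4-hydroxy-8-methylidene hydroazul-9-en-6-one (C5 epimers) | C[C@@]12C=CC(=C)CC(=O)C1[C@@](CC2)(C(C)C)O | intermediate
19 | trans-fused hydroxy cyclohepta-2,4-dienone (C6=O, C7=C8, C9=C10) | CC1=CC(=O)[C@@H]2[C@@](C)(C=C1)CC[C@@]2(O)C(C)C | intermediate
20 | C10 pinacol allylboronate, β,γ-unsaturated C6 ketone | CC1(C)OB(OC1(C)C)[C@@H]2C=C(C)CC(=O)[C@@H]3[C@]2(C)CC[C@@]3(O)C(C)C | intermediate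
21 | C4,C6 anti-diol boronate | CC1(C)OB(OC1(C)C)[C@@H]2C=C(C)C[C@H](O)[C@@H]3[C@]2(C)CC[C@@]3(O)C(C)C | intermediate
22 | C6 benzoate boronate | CC1(C)OB(OC1(C)C)[C@@H]2C=C(C)C[C@H](OC(=O)c4ccccc4)[C@@H]3[C@]2(C)CC[C@@]3(O)C(C)C | intermediate
23 | C10 allylic alcohol, C6 benzoate | O[C@@H]1C=C(C)C[C@H](OC(=O)c2ccccc2)[C@@H]2[C@]1(C)CC[C@@]2(O)C(C)C | intermediate
24 | angelic acid, (Z)-2-methylbut-2-enoic acid | C/C=C(/C)C(=O)O | starting material
25 | angelic 2,4,6-trichlorobenzoic anhydride (not isolated) | C/C=C(/C)C(=O)OC(=O)c1c(Cl)cc(Cl)cc1Cl | intermediate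
26 | target CNP0397959.1 (C10 angelate, C6 benzoate, C4 tertiary alcohol) | C/C=C(/C)C(=O)O[C@@H]1C=C(C)C[C@H](OC(=O)c2ccccc2)[C@@H]2[C@]1(C)CC[C@@]2(O)C(C)C | target

**Step count and risks**

Total: 17 steps. Longest linear sequence: 15 steps from 1 (steps 1-4 and 7-17); the two-step silyl reagent branch (steps 5-6) joins at step 7.

Step 9 (the labelled step). The cascade may stop after the 1,2-addition or the Brook shift (protonation of the siloxyallyl anion, retro-addition of the enolate), the [3,3] shift may be too slow at the fully substituted C1 terminus, C1-C10 bonding may occur on the wrong face, or released methoxide may strip the enol silyl ether. The fallback uses known chemistry, sets out from 4 and comes back at 19: the quaternary centre is made by 1,2-allylation and anionic oxy-Cope shift with 1,3-chirality transfer, and the seven-membered ring by olefin metathesis. Asymmetric allylboration of 4 with the enantiomer of B-allyldiisopinocampheylborane that delivers the 6S carbinol should give the (6S)-homoallylic alcohol F1 (a wrong C6 epimer can be corrected by oxidation and Corey-Bakshi-Shibata reduction). KH and 18-crown-6 in THF should then trigger the oxy-Cope shift through the chair in which the C6 hydrogen, not the alkoxide, points at the C1 methyl (allylic 1,3-strain); this carries the allyl group to the isopropyl face of C1 and gives, after protonation, the 1-allyl-1-methyl cyclopentane carbaldehyde F2. Addition of 2-methylallylmagnesium chloride gives the carbinol F3, Dess-Martin oxidation the β,γ-unsaturated ketone F4, and ring-closing metathesis with the second-generation Hoveyda-Grubbs catalyst (H2IMes)Cl2Ru=CH(2-iPrOC6H4) in toluene at 80 °C the bicyclic cycloheptenone F5 (C8=C9, C10 still CH2). Dehydrogenation with chloranil in hot tert-butanol, the classical conversion of enones into linear dienones, gives the TES-protected dienone F6, and HF·pyridine followed by DBU gives 19.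

Step 13. Borylation may go 1,4 to C8, Cu-B addition at C10 next to the quaternary C1 may be sluggish or unselective between faces, and the allylboronate may conjugate or protodeboronate under the basic catalyst before it is used. The fallback sets out from 19 and comes back at 26: oxygen is placed on C10 by epoxidation and reductive opening, and the two esters are introduced in reverse order. Buffered m-CPBA should epoxidise the more electron-rich distal C9=C10 bond anti to the C1 methyl to give the γ,δ-epoxy enone F7. SmI2 in THF/MeOH at -78 °C should open the epoxide at C9 and, after kinetic α-protonation, give the C10-hydroxy β,γ-unsaturated ketone F8. Its only secondary hydroxyl is angeloylated through 25 as in step 17 to give the keto angelate F9, Evans-Saksena reduction as in step 14 gives the C6 alcohol F10, and benzoylation (BzCl, pyridine, no DMAP) gives 26.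

Step 7. The silyl anion may deprotonate or reduce the hindered hydroxy enal instead of adding, the α-silyl alkoxide may undergo Brook shift and protonation, or hydrolysis of the Si-N bond may outrun ring closure. The fallback sets out from 5, comes back at 11 and also replaces step 8: the acylsilane is made at the carboxylic acid oxidation level. Pinnick oxidation (NaClO2, NaH2PO4, 2-methylbut-2-ene) of 5 gives the hydroxy acid F11, and EDC/HOBt coupling with morpholine the hydroxy morpholine amide F12. Addition of 8 (2.2 equiv, THF, -78 °C) stops at the tetrahedral adduct, which on acetic acid work-up collapses to the open aminosilyl acylsilane F13 (not isolated); its C4-OH displaces diethylamine from silicon to give 11.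

**Further compounds**

F1 | step 9 | (6S)-homoallylic alcohol from allylation of 4 | CC1=C([C@@H](O)CC=C)[C@](O[Si](CC)(CC)CC)(C(C)C)CC1
F2 | step 9 | 1-allyl-1-methyl cyclopentane carbaldehyde (allyl on the isopropyl face, C5 epimers) | C=CC[C@@]1(C)CC[C@@](O[Si](CC)(CC)CC)(C(C)C)C1C=O
F3 | step 9 | 2-methylallyl carbinol at C6 | C=CC[C@@]1(C)CC[C@@](O[Si](CC)(CC)CC)(C(C)C)C1C(O)CC(C)=C
F4 | step 9 | β,γ-unsaturated C6 ketone (metathesis precursor) | C=CC[C@@]1(C)CC[C@@](O[Si](CC)(CC)CC)(C(C)C)C1C(=O)CC(C)=C
F5 | step 9 | bicyclic cycloheptenone (C6=O, C8=C9, C10 CH2, O4-TES) | CC1=CC[C@@]2(C)CC[C@@](O[Si](CC)(CC)CC)(C(C)C)C2C(=O)C1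
F6 | step 9 | TES ether of the dienone 19 (C5 epimers) | CC1=CC(=O)C2[C@@](C)(C=C1)CC[C@@]2(O[Si](CC)(CC)CC)C(C)C
F7 | step 13 | C9,C10-epoxy enone (epoxide anti to the C1 methyl) | CC1=CC(=O)[C@@H]2[C@@](C)([C@@H]3O[C@@H]31)CC[C@@]2(O)C(C)C
F8 | step 13 | C10-hydroxy β,γ-unsaturated C6 ketone | O[C@@H]1C=C(C)CC(=O)[C@@H]2[C@]1(C)CC[C@@]2(O)C(C)C
F9 | step 13 | C10 angelate, C6 ketone | C/C=C(/C)C(=O)O[C@@H]1C=C(C)CC(=O)[C@@H]2[C@]1(C)CC[C@@]2(O)C(C)C
F10 | step 13 | C10 angelate, C6 alcohol | C/C=C(/C)C(=O)O[C@@H]1C=C(C)C[C@H](O)[C@@H]2[C@]1(C)CC[C@@]2(O)C(C)C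
F11 | step 7 | (R)-5-hydroxy-5-isopropyl-2-methylcyclopent-1-ene-1-carboxylic acid | CC1=C(C(=O)O)[C@](O)(C(C)C)CC1
F12 | step 7 | morpholine amide of F11 | CC1=C(C(=O)N2CCOCC2)[C@](O)(C(C)C)CC1
F13 | step 7 | open (diethylamino)diphenylsilyl acylsilane with free C4-OH | CC1=C(C(=O)[Si](N(CC)CC)(c2ccccc2)c2ccccc2)[C@](O)(C(C)C)CC1
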